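**Assumption:** the target has no stereocentre and no hindered axis, so "single enantiomer" is taken to mean the single constitutional isomer drawn. Unprimed locants (C8, C4') refer to the chlorinated isoflavone, double-primed locants (C8'') to the other. Compounds 1, 2, 4 and 8 are taken as catalogue chemicals.

## The problem

Bisoflavolin I is two genistein units joined head to tail by one diaryl ether, C4'–O–C8''. The unit that gives its B ring to the ether carries Cl at C8; the other carries the ether oxygen at C8''. There is no stereocentre, so the difficulty is regiochemical. Each A ring is a phloroglucinol whose C6 and C8 are almost equally nucleophilic, so "8 and not 6" must be secured twice, once for Cl and once for O. The ether carbon C8'' is electron-rich and di-ortho-substituted (between O1''/C8a'' and O7''/C7''), which makes it a poor electrophile for SNAr or Ullmann chemistry on a finished chromone. The two halves carry the same functional groups (five phenols, two γ-pyranones), so a late reaction on one half has no handle to spare the other. The pyranones open in hot base, 5-hydroxy-8-substituted chromones can isomerise to 6-substituted ones in hot mineral acid (Wessely–Moser), and the aryl chloride forbids hydrogenolysis.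

The feature that the plan exploits is this: in both A rings the C8 substituent (Cl on C8, the ether O on C8'') sits between the oxygens on C7 and C8a. Each A ring is therefore a 2-substituted 1,3,5-trioxygenated benzene that is C2v-symmetric until C4 is attached. Once it is acylated, the C8 substituent makes the oxygen destined to become O1 (or O1'') the only carbonyl-flanking oxygen that is di-ortho-substituted.

## Retrosynthesis

**14 ⇒ 13.** The five O–CH3 bonds are cut. Methyl is chosen over benzyl, MOM or silyl because the methyl ethers are the handles of the regiochemical programme below and survive Friedel–Crafts, base and BCl3 chemistry. The forward reaction is one exhaustive BBr3 demethylation under conditions that spare the ether, the chloride and the pyranones.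

**13 ⇒ 10 (key disconnection, through 11 and 12).** In both pyranone rings the O1–C2 and C2–C3 bonds (and O1''–C2'', C2''–C3'') are cut, the C2 carbons are removed as a C1 reagent, and O1 and O1'' are re-methylated. The precursor 10 is an acyclic heptamethoxy diketone with no heterocycle. Against closing the rings one at a time, or joining two finished isoflavones, this cut turns both "8 versus 6" questions into one question: which of two OMe groups flanking each ketone is removed. The C8 substituents answer it. The forward reaction must demethylate one specific ortho-OMe at each ketone and then annulate twice.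

**10 ⇒ 7 + 8 (through 9).** The aryl ketone bond C4–C4a is cut. Arene 8 has two equivalent free positions, each between two OMe groups, so the Friedel–Crafts acylation has no regiochemical choice and puts Cl on the carbon that becomes C8. The forward reaction must acylate 8 faster than the remaining CH of the already acylated ring of 7.

**7 ⇒ 6 ⇒ 3 + 4 (through 5).** The aryl ketone bond C4''–C4a'' is cut. The trimethoxyphenoxy ring of 3 is symmetric with two equivalent CH positions, so again one product is possible. The acid of the second arm stays masked as its methyl ester until this ring has been deactivated by acylation; otherwise it would acylate its own molecule.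

**3 ⇒ 1 + 2.** The C4'–O bond is cut at the stage of two simple benzenes. The hindered partner (phenol 1, flanked by two OMe) becomes the nucleophile and the unhindered aryl iodide 2 the electrophile, which is the favourable polarity for an Ullmann ether synthesis. Cutting C8''–O instead would need a di-ortho-substituted electron-rich aryl halide as electrophile.

## Roads not taken

**Alternative 1:** the most obvious cut is the C8''–O bond between two finished, protected isoflavones. The forward key step would be a copper-mediated Ullmann coupling of the 8-iodide A1 with the 4'-phenol A2 to give 13. The chosen plan is better for three reasons: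
- The C–I carbon of A1 is electron-rich and flanked by the pyranone oxygen and 7-OMe, so oxidative addition is slow and protodeiodination competes, at temperatures where phenoxide can open the pyranone.
- A2 needs a free 4'-OH beside protected 5- and 7-oxygens, which is the reverse of the phenol reactivity order of the parent isoflavone (7 > 4' > 5), so it needs its own de novo synthesis.
- Both monomers need a C8-selective halogenation, and the total step count roughly doubles.

**Alternative 2:** a biomimetic cut of the same bond by oxidative phenol cross-coupling of 8-chlorogenistein A3 with genistein A4, giving 14 in one step. The 4'-phenoxyl radical carries spin at O, C3' and C5', and the A-ring phenoxyl at C6 and C8, so C–C and C–O homo- and cross-dimers and oligomers are all open. Nothing in the substrates tells the two partners apart, since the chlorine of A3 is remote from its reacting 4'-OH. A3 itself would need a chlorination of A4 selective for C8 over C6 and C3'. The chosen plan replaces this unguided selection by one that the substrate dictates.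

**Alternative 3:** cut both C3–C1' bonds (Suzuki logic). The 3-iodochromones A5 and A6 would be made by enaminone/iodine cyclisation; A6 would be coupled at C3–I with an anisylboron reagent, borylated at the aryl bromide to A7, and joined to A5 to give 13. The acetophenones behind A5 and A6 pose the same "which oxygen becomes O1" question, so nothing is gained there. The plan adds three palladium steps, needs ArI/ArBr/ArCl chemoselectivity, and uses base-sensitive 3-iodochromones. It is about twice as long.

Key step: step 5

## Route

Step 1
Reactants: 1 2,4,6-trimethoxyphenol; 2 methyl 2-(4-iodophenyl)acetate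
Product: 3 methyl 2-[4-(2,4,6-trimethoxyphenoxy)phenyl]acetate
Conditions: CuI (10 mol %), picolinic acid (20 mol %), K3PO4, degassed DMSO, 90 °C, Ar
Reagents that add atoms: none
Why: Ullmann-type Cu(I)/picolinate C–O coupling, which tolerates di-ortho-substituted phenols when the aryl iodide is unhindered; the hindered, electron-rich partner is deliberately the nucleophile. K3PO4 is too weak to cleave or enolise the methyl arylacetate, and exclusion of air keeps 1 from oxidising to a quinone.

Step 2
Reactants: 3 methyl 2-[4-(2,4,6-trimethoxyphenoxy)phenyl]acetate; 4 2-(4-methoxyphenyl)acetic acid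
Product: 6 methyl 2-(4-{2,4,6-trimethoxy-3-[2-(4-methoxyphenyl)acetyl]phenoxy}phenyl)acetate, via mixed anhydride 5 (not isolated)
Conditions: (CF3CO)2O, 85% H3PO4 (cat.), CH2Cl2, 0 °C → rt
Reagents that add atoms: none
Why: Friedel–Crafts acylation through the mixed trifluoroacetic anhydride; the trimethoxyphenoxy ring is by far the most nucleophilic arene present and its two free positions are equivalent, so one regioisomer can form, and the new acyl group deactivates the ring against a second acylation. Metal-free conditions avoid premature Lewis-acid demethylation and leave the ester intact.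

Step 3
Reactants: 6 methyl 2-(4-{2,4,6-trimethoxy-3-[2-(4-methoxyphenyl)acetyl]phenoxy}phenyl)acetate
Product: 7 2-(4-{2,4,6-trimethoxy-3-[2-(4-methoxyphenyl)acetyl]phenoxy}phenyl)acetic acid
Conditions: LiOH·H2O, THF/H2O, rt; then 1 M HCl
Reagents that add atoms: lithium hydroxide, [Li+].[OH-]; water, O
Why: Saponification of the methyl ester; the ketone, the aryl methyl ethers and the diaryl ether are inert to aqueous LiOH at room temperature. The acid is freed only after the electron-rich ring has been deactivated, so it cannot acylate its own molecule in step 4.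

Step 4
Reactants: 7 2-(4-{2,4,6-trimethoxy-3-[2-(4-methoxyphenyl)acetyl]phenoxy}phenyl)acetic acid; 8 2-chloro-1,3,5-trimethoxybenzene (3 equiv)
Product: 10 1-(3-chloro-2,4,6-trimethoxyphenyl)-2-(4-{2,4,6-trimethoxy-3-[2-(4-methoxyphenyl)acetyl]phenoxy}phenyl)ethan-1-one, via mixed anhydride 9 (not isolated)
Conditions: (CF3CO)2O, 85% H3PO4 (cat.), CH2Cl2, 0 °C → rt
Reagents that add atoms: none
Why: Second Friedel–Crafts acylation through a mixed anhydride; the two free positions of 8 are equivalent (each between two OMe), so no regiochemical choice arises and Cl lands on the carbon that becomes C8. Excess 8 should out-compete the last CH of the acylated ring of 7, which is deactivated by a meta-acyl and a meta-aryloxy group.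

Step 5
Reactants: 10 1-(3-chloro-2,4,6-trimethoxyphenyl)-2-(4-{2,4,6-trimethoxy-3-[2-(4-methoxyphenyl)acetyl]phenoxy}phenyl)ethan-1-one
Product: 13 8-chloro-3-(4-{[5,7-dimethoxy-3-(4-methoxyphenyl)-4-oxo-4H-chromen-8-yl]oxy}phenyl)-5,7-dimethoxy-4H-chromen-4-one, via bis-phenol 11 (not isolated), via bis-enaminone 12 (not isolated)
Conditions: BCl3 (5 equiv), CH2Cl2, −78 → 0 °C; MeOH quench, evaporate; then Me2NCH(OMe)2 (6 equiv), PhMe, 100 °C
Reagents that add atoms: N,N-dimethylformamide dimethyl acetal, COC(OC)N(C)C
Why: Stage 1 is a chelation-controlled ortho-demethylation of aryl ketones by BCl3: boron binds the carbonyl oxygen, closes a six-membered chelate onto one flanking OMe, and chloride removes that methyl as MeCl. Each ketone of 10 has two flanking OMe groups, and the one next to C–Cl (future ring A) or next to the C–OAr ether (future ring A'') is di-ortho-substituted, twisted out of the ring plane and therefore the more Lewis-basic and more strained; this is the selection that turns 2,3,4,6-tetramethoxyaryl ketones into 2-hydroxy-3,4,6-trimethoxyaryl ketones (the standard entry to 5,7,8-trioxygenated flavonoids) and that lets Lewis acids pick the central OMe of a 1,2,3-trimethoxyarene. Once one oxygen is locked in the O–B–O chelate the second flanking OMe is no longer activated, and the para-OMe groups and the anisyl OMe, which cannot chelate, should be untouched at or below 0 °C. Methanolysis releases bis-phenol 11, in which exactly one OH flanks each carbonyl. Stage 2 is the standard enaminone annulation of 2-hydroxydeoxybenzoins: the acetal condenses at each doubly activated benzylic CH2 to give 12, the chelated phenol adds to the enaminone β-carbon in a 6-endo-trig oxa-Michael addition, and Me2NH is eliminated, which closes each γ-pyranone ring (O1–C2 and O1''–C2''; C2 and C2'' come from the reagent). The only selectivity needed is which oxygen becomes O1 and O1'', and the C8 substituents themselves secure it, so Cl ends at C8 and the ether at C8'' without any protecting-group distinction between the halves. No stereocentre is formed.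

Step 6
Reactants: 13 8-chloro-3-(4-{[5,7-dimethoxy-3-(4-methoxyphenyl)-4-oxo-4H-chromen-8-yl]oxy}phenyl)-5,7-dimethoxy-4H-chromen-4-one
Product: 14 8-chloro-3-(4-{[5,7-dihydroxy-3-(4-hydroxyphenyl)-4-oxo-4H-chromen-8-yl]oxy}phenyl)-5,7-dihydroxy-4H-chromen-4-one (bisoflavolin I)
Conditions: BBr3 (15 equiv), CH2Cl2, −78 °C → rt; then H2O
Reagents that add atoms: none
Why: Exhaustive Lewis-acid cleavage of the five aryl methyl ethers, a routine end game for polymethoxyisoflavones; the C5 and C5'' ethers go first through chelation to C4=O. The diaryl ether, the aryl chloride and the pyranones are inert to BBr3, and working at or below room temperature instead of in hot HBr or HI avoids Wessely–Moser ring-opening that could move the C8 substituents to C6.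

## Compound list

1 | 2,4,6-trimethoxyphenol | COc1cc(OC)c(O)c(OC)c1 | starting material
2 | methyl 2-(4-iodophenyl)acetate | COC(=O)Cc1ccc(I)cc1 | starting material
3 | methyl 2-[4-(2,4,6-trimethoxyphenoxy)phenyl]acetate | COC(=O)Cc1ccc(Oc2c(OC)cc(OC)cc2OC)cc1 | intermediate
4 | 2-(4-methoxyphenyl)acetic acid | COc1ccc(CC(=O)O)cc1 | starting material
5 | 2-(4-methoxyphenyl)acetic trifluoroacetic anhydride | COc1ccc(CC(=O)OC(=O)C(F)(F)F)cc1 | intermediate (not isolated)
6 | methyl 2-(4-{2,4,6-trimethoxy-3-[2-(4-methoxyphenyl)acetyl]phenoxy}phenyl)acetate | COC(=O)Cc1ccc(Oc2c(OC)cc(OC)c(C(=O)Cc3ccc(OC)cc3)c2OC)cc1 | intermediate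
7 | 2-(4-{2,4,6-trimethoxy-3-[2-(4-methoxyphenyl)acetyl]phenoxy}phenyl)acetic acid | OC(=O)Cc1ccc(Oc2c(OC)cc(OC)c(C(=O)Cc3ccc(OC)cc3)c2OC)cc1 | intermediate
8 | 2-chloro-1,3,5-trimethoxybenzene | COc1cc(OC)c(Cl)c(OC)c1 | starting material
9 | 2-(4-{2,4,6-trimethoxy-3-[2-(4-methoxyphenyl)acetyl]phenoxy}phenyl)acetic trifluoroacetic anhydride | O=C(Cc1ccc(Oc2c(OC)cc(OC)c(C(=O)Cc3ccc(OC)cc3)c2OC)cc1)OC(=O)C(F)(F)F | intermediate (not isolated)
10 | 1-(3-chloro-2,4,6-trimethoxyphenyl)-2-(4-{2,4,6-trimethoxy-3-[2-(4-methoxyphenyl)acetyl]phenoxy}phenyl)ethan-1-one | COc1ccc(CC(=O)c2c(OC)cc(OC)c(Oc3ccc(CC(=O)c4c(OC)cc(OC)c(Cl)c4OC)cc3)c2OC)cc1 | intermediate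
11 | 1-(3-chloro-2-hydroxy-4,6-dimethoxyphenyl)-2-(4-{2-hydroxy-4,6-dimethoxy-3-[2-(4-methoxyphenyl)acetyl]phenoxy}phenyl)ethan-1-one | COc1ccc(CC(=O)c2c(OC)cc(OC)c(Oc3ccc(CC(=O)c4c(OC)cc(OC)c(Cl)c4O)cc3)c2O)cc1 | intermediate (not isolated)
12 | 1-(3-chloro-2-hydroxy-4,6-dimethoxyphenyl)-3-(dimethylamino)-2-[4-(3-{3-(dimethylamino)-2-(4-methoxyphenyl)prop-2-enoyl}-2-hydroxy-4,6-dimethoxyphenoxy)phenyl]prop-2-en-1-one (C=C geometry not defined; either isomer cyclises) | COc1ccc(cc1)C(=CN(C)C)C(=O)c1c(OC)cc(OC)c(Oc2ccc(cc2)C(=CN(C)C)C(=O)c2c(OC)cc(OC)c(Cl)c2O)c1O | intermediate (not isolated)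
13 | 8-chloro-3-(4-{[5,7-dimethoxy-3-(4-methoxyphenyl)-4-oxo-4H-chromen-8-yl]oxy}phenyl)-5,7-dimethoxy-4H-chromen-4-one (penta-O-methylbisoflavolin I) | COc1ccc(cc1)-c1coc2c(Oc3ccc(cc3)-c3coc4c(Cl)c(OC)cc(OC)c4c3=O)c(OC)cc(OC)c2c1=O | intermediate
14 | bisoflavolin I, 8-chloro-3-(4-{[5,7-dihydroxy-3-(4-hydroxyphenyl)-4-oxo-4H-chromen-8-yl]oxy}phenyl)-5,7-dihydroxy-4H-chromen-4-one | O=c1c(-c2ccc(Oc3c(O)cc(O)c4c(=O)c(-c5ccc(O)cc5)coc34)cc2)coc2c(Cl)c(O)cc(O)c12 | target

## Step count and least certain steps

Total steps: 6. Longest linear sequence: 6 (from 1 and 2 to 14).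

**Step 5 (key step).** The most likely failure is incomplete site-selectivity of the ortho-demethylation at the chlorine-flanked ketone. Chlorine is smaller and a poorer donor than an alkoxy neighbour, and the precedent is closest for oxygen-flanked methoxy groups. Cleavage of the H-flanked OMe would lead, after annulation, to the 6-chloro series. Over-demethylation by excess BCl3 and re-methylation of the phenols by the acetal are lesser risks.

The fallback replaces the pre-installed chlorine by a late chlorination. It sets out from 7, which would be acylated under the step 4 conditions (through 9) with commercial 1,3,5-trimethoxybenzene to the chlorine-free diketone 1-(2,4,6-trimethoxyphenyl)-2-(4-{2,4,6-trimethoxy-3-[2-(4-methoxyphenyl)acetyl]phenoxy}phenyl)ethan-1-one F1. The new ketone is symmetric, so only the aryloxy-flanked selection remains to be made. BCl3 followed by methanol should give the chlorine-free bis-phenol F2, and the formamide acetal should give, through the chlorine-free bis-enaminone F3, the chlorine-free penta-O-methyl bis-isoflavone F4. One equivalent of N-chlorosuccinimide in DMF at room temperature should then chlorinate C8 of the 5,7-dimethoxychromone unit, the position at which 5,7-dialkoxychromones are halogenated. C6'' (between two OMe, with C8'' blocked) and the anisyl ring should react more slowly. This returns to the route at 13.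

**Step 4.** The most likely failure is loss of chemoselectivity in the electrophilic substitution. The mixed anhydride may acylate the remaining CH of the tetraoxygenated ring of a second molecule of 7 (oligomerisation), or the enolisable deoxybenzoin may be trifluoroacetylated, because 8 is slightly deactivated by chlorine.

The fallback makes the same ketone by cross-coupling, so that ring nucleophilicity no longer matters. It sets out from 7, which oxalyl chloride with catalytic DMF would convert into 2-(4-{2,4,6-trimethoxy-3-[2-(4-methoxyphenyl)acetyl]phenoxy}phenyl)acetyl chloride F5. Separately, 8 would be lithiated between two methoxy groups (n-BuLi, THF, 0 °C) to (3-chloro-2,4,6-trimethoxyphenyl)lithium F6 and transmetalated with ZnCl2 to chlorido(3-chloro-2,4,6-trimethoxyphenyl)zinc F7. A Pd(PPh3)4-catalysed acyl Negishi coupling of F5 with F7, which tolerates the second ketone, comes back to the route at 10.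

**Step 1.** The most likely failure is oxidative degradation of the very electron-rich phenol 1 under copper catalysis, together with slow C–O bond formation at the doubly ortho-substituted phenoxide and some ester cleavage by phosphate.

The fallback is metal-free. It sets out from 1, which would undergo SNAr with 4-fluoroacetophenone (K2CO3, DMF, 120 °C) to give 1-[4-(2,4,6-trimethoxyphenoxy)phenyl]ethan-1-one F8. A Willgerodt–Kindler reaction (sulfur, morpholine, 130 °C) would move the oxidation state to the terminal carbon, giving 1-(morpholin-4-yl)-2-[4-(2,4,6-trimethoxyphenoxy)phenyl]ethane-1-thione F9. Alkaline hydrolysis would give 2-[4-(2,4,6-trimethoxyphenoxy)phenyl]acetic acid F10, and Fischer esterification (MeOH, cat. H2SO4) would return to the route at 3.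

## Further compounds

F1 | step 5 | 1-(2,4,6-trimethoxyphenyl)-2-(4-{2,4,6-trimethoxy-3-[2-(4-methoxyphenyl)acetyl]phenoxy}phenyl)ethan-1-one | COc1ccc(CC(=O)c2c(OC)cc(OC)c(Oc3ccc(CC(=O)c4c(OC)cc(OC)cc4OC)cc3)c2OC)cc1
F2 | step 5 | 1-(2-hydroxy-4,6-dimethoxyphenyl)-2-(4-{2-hydroxy-4,6-dimethoxy-3-[2-(4-methoxyphenyl)acetyl]phenoxy}phenyl)ethan-1-one | COc1ccc(CC(=O)c2c(OC)cc(OC)c(Oc3ccc(CC(=O)c4c(OC)cc(OC)cc4O)cc3)c2O)cc1
F3 | step 5 | 3-(dimethylamino)-2-[4-(3-{3-(dimethylamino)-2-(4-methoxyphenyl)prop-2-enoyl}-2-hydroxy-4,6-dimethoxyphenoxy)phenyl]-1-(2-hydroxy-4,6-dimethoxyphenyl)prop-2-en-1-one | COc1ccc(cc1)C(=CN(C)C)C(=O)c1c(OC)cc(OC)c(Oc2ccc(cc2)C(=CN(C)C)C(=O)c2c(OC)cc(OC)cc2O)c1O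
F4 | step 5 | 3-(4-{[5,7-dimethoxy-3-(4-methoxyphenyl)-4-oxo-4H-chromen-8-yl]oxy}phenyl)-5,7-dimethoxy-4H-chromen-4-one | COc1ccc(cc1)-c1coc2c(Oc3ccc(cc3)-c3coc4cc(OC)cc(OC)c4c3=O)c(OC)cc(OC)c2c1=O
F5 | step 4 | 2-(4-{2,4,6-trimethoxy-3-[2-(4-methoxyphenyl)acetyl]phenoxy}phenyl)acetyl chloride | COc1ccc(CC(=O)c2c(OC)cc(OC)c(Oc3ccc(CC(Cl)=O)cc3)c2OC)cc1
F6 | step 4 | (3-chloro-2,4,6-trimethoxyphenyl)lithium | COc1cc(OC)c([Li])c(OC)c1Cl
F7 | step 4 | chlorido(3-chloro-2,4,6-trimethoxyphenyl)zinc | COc1cc(OC)c([Zn]Cl)c(OC)c1Cl
F8 | step 1 | 1-[4-(2,4,6-trimethoxyphenoxy)phenyl]ethan-1-one | CC(=O)c1ccc(Oc2c(OC)cc(OC)cc2OC)cc1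
F9 | step 1 | 1-(morpholin-4-yl)-2-[4-(2,4,6-trimethoxyphenoxy)phenyl]ethane-1-thione | S=C(Cc1ccc(Oc2c(OC)cc(OC)cc2OC)cc1)N1CCOCC1
F10 | step 1 | 2-[4-(2,4,6-trimethoxyphenoxy)phenyl]acetic acid | OC(=O)Cc1ccc(Oc2c(OC)cc(OC)cc2OC)cc1
A1 | alternative 1 | 8-iodo-5,7-dimethoxy-3-(4-methoxyphenyl)-4H-chromen-4-one | COc1ccc(cc1)-c1coc2c(I)c(OC)cc(OC)c2c1=O
A2 | alternative 1 | 8-chloro-3-(4-hydroxyphenyl)-5,7-dimethoxy-4H-chromen-4-one | COc1cc(OC)c2c(=O)c(-c3ccc(O)cc3)coc2c1Cl
A3 | alternative 2 | 8-chlorogenistein, 8-chloro-5,7-dihydroxy-3-(4-hydroxyphenyl)-4H-chromen-4-one | O=c1c(-c2ccc(O)cc2)coc2c(Cl)c(O)cc(O)c12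
A4 | alternative 2 | genistein, 5,7-dihydroxy-3-(4-hydroxyphenyl)-4H-chromen-4-one | O=c1c(-c2ccc(O)cc2)coc2cc(O)cc(O)c12
A5 | alternative 3 | 8-chloro-3-iodo-5,7-dimethoxy-4H-chromen-4-one | COc1cc(OC)c2c(=O)c(I)coc2c1Cl
A6 | alternative 3 | 8-(4-bromophenoxy)-3-iodo-5,7-dimethoxy-4H-chromen-4-one | COc1cc(OC)c2c(=O)c(I)coc2c1Oc1ccc(Br)cc1
A7 | alternative 3 | 5,7-dimethoxy-3-(4-methoxyphenyl)-8-[4-(4,4,5,5-tetramethyl-1,3,2-dioxaborolan-2-yl)phenoxy]-4H-chromen-4-one | COc1ccc(cc1)-c1coc2c(Oc3ccc(cc3)B3OC(C)(C)C(C)(C)O3)c(OC)cc(OC)c2c1=O
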